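We read delta at 4.0 h, so we ask what has become of one partner molecule by then. It may lie unused, stop in a mono adduct, or end in double product.

| setting | Saturday's | Tuesday's | Thursday's | delta | zeta | alpha |
|---|---|---|---|---|---|---|
| substrate | 0.42 M | 0.42 M | 0.42 M | 0.42 M | 0.42 M | 0.42 M |
| partner | 0.25 M | 0.60 M | 1.3 M | 0.336 M | 1.68 M | 0.210 M |
| remark | run made earlier | run made earlier | run made earlier |  |  |  |
| time |  |  |  | 4.0 h | 4.0 h | 4.0 h |

| run | time / h | double product / % | first product / % | substrate / % |
|---|---|---|---|---|
| Saturday's | 0.833 | 3 | 11 | 69 |
| Saturday's | 1.50 | 4 | 13 | 58 |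
| Saturday's | 2.50 | 5 | 16 | 52 |
| Saturday's | 3.00 | 5 | 18 | 49 |
| Saturday's | 4.00 | 7 | 21 | 46 |
| Tuesday's | 0.333 | 3 | 12 | 66 |
| Tuesday's | 0.667 | 5 | 18 | 49 |
| Tuesday's | 1.00 | 7 | 23 | 42 |
| Tuesday's | 2.00 | 17 | 26 | 25 |
| Tuesday's | 4.00 | 32 | 28 | 15 |
| Thursday's | 0.333 | 7 | 21 | 39 |
| Thursday's | 1.00 | 28 | 28 | 15 |
| Thursday's | 2.00 | 58 | 24 | 5 |
| Thursday's | 3.00 | 69 | 21 | 2 |
| Thursday's | 4.00 | 78 | 20 | 1 |

(standard deviation of a reading: 1.5 percentage points)

1. which of these holds the largest part of the substrate at the end of delta (first product / other mono adduct / double product / substrate)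
2. which of these holds the largest part of the substrate at the end of zeta (first product / other mono adduct / double product / substrate)
3. which of these holds the largest part of the substrate at the end of alpha (first product / other mono adduct / double product / substrate)
4. amount of double product at the end of delta, in percent of the substrate charged

- a reading or a percentage of first product counts all its forms, free or not
- a reading of substrate is of its free form alone

Let w be the chance that a charged partner molecule sits in double product at that time: twice the moles of double product over the moles of partner charged. Saturday's reading gives w = 0.235.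

Tuesday: w = 0.448

Thursday: w = 0.504

So w is larger in Tuesday's run than in Saturday's, and larger in Thursday's run than in Tuesday's. Each reading carries a scatter of 1.5 percentage points, and the bounds below carry it too.

Delta charges less partner than substrate, so partner is the limiting reagent. We bracket delta's double product from both sides, and the two inner bounds assume that w rises with partner charge between Saturday's and Tuesday's runs.

Widest top, w = one: 40.0%

Tighter top, Tuesday's w: 17.9%

Floor, Saturday's w: 9.41%

If double product bends upward with partner between these runs, as the rising w suggests, the straight line joining them lies above delta.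

Tightest top: 13.1%

We commit to the middle, 11.3%.

The forecast names substrate for delta, double product for zeta and substrate for alpha, and gives delta 12% double product (range 9% to 16%), above our middle, adding “Interpolating the runs gives about 13”.

The flasks end with substrate largest in delta at 35.7%, double product largest in zeta at 89.3%, and substrate largest in alpha at 53.3%. Delta holds 11.3% double product.

    substrate + partner → first product (k = 2.49 × 10⁻⁴ L mol⁻¹ s⁻¹)
    substrate + partner → other mono adduct (k = 3.03 × 10⁻⁴ L mol⁻¹ s⁻¹)
    partner + first product → double product (k = 1.45 × 10⁻⁴ L mol⁻¹ s⁻¹)
    partner + other mono adduct → double product (k = 3.63 × 10⁻⁴ L mol⁻¹ s⁻¹)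
    partner → decomposed reagent (k = 9.35 × 10⁻⁶ s⁻¹)
    substrate + first product ⇌ idle adduct, settled at all times (K = 2.80 L mol⁻¹)
    substrate → decomposition product (k = 2.81 × 10⁻⁷ s⁻¹)

Delta's w is 0.283, between Saturday's and Tuesday's , with 9.7% of its partner unused. Now take delta with partner raised to 0.57 M. The same reckoning gives a floor of 16.0% from Saturday's w and a top of 29.9% from the straight line. That flask ends with w = 0.424 and 28.8% double product, above the floor and below the straight line.

The numbers in the tables are simulated for an exercise; noise was put on by code.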